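Numbering the heptane chain C1 (benzylic carbon on the methoxycatechol ring A) to C7 (on the phenol ring B), the C5 oxygen sits 1,5 to the oxidisable benzylic C1–H of electron-rich ring A. The route therefore ties C1–O–C5 into a temporary oxane and disconnects C1–C2. The precursor is the ring-A benzyl ether of an (S)-C5 carbinol that carries a C2=C3 enol acetate; oxidative ionisation of C1–H and capture by the enol acetate forge C1–C2, close a cis-2,6-disubstituted oxan-4-one and set C1 in one operation. Inside that ring C5 dictates the face of C3 reduction, and hydrogenolysis of the benzylic C1–O bond then reopens it to the syn-(3R,5S)-diol.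

Key step: step 8

Remark on the chemistry: by atom count the cyclisation precursor has to be a hex-1-en-2-yl acetate (chain carbons C2–C7, ether oxygen on its C4, ring B on its C6). A hept-1-en-2-yl acetate would give a tether one carbon too long, so compound 12 is named and drawn as the hexenyl acetate.

Assumption: compounds 1, 5 and 6 are commercially available. All three phenols are carried as benzyl ethers so that a single hydrogenolysis ends the synthesis.

Step 1
Reactants: 1 3,4-dihydroxy-5-methoxybenzaldehyde
Product: 2 3,4-bis(benzyloxy)-5-methoxybenzaldehyde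
Conditions: BnBr (2.3 equiv), K2CO3, DMF, 60 °C
Reagents that add atoms: benzyl bromide, BrCc1ccccc1
Why: Double Williamson O-alkylation of the two phenols with carbonate base in a polar aprotic solvent is routine for catechol aldehydes and leaves the aldehyde and the methyl ether untouched.

Step 2
Reactants: 2 3,4-bis(benzyloxy)-5-methoxybenzaldehyde
Product: 3 [3,4-bis(benzyloxy)-5-methoxyphenyl]methanol
Conditions: NaBH4, MeOH–THF, 0 °C; aqueous work-up
Reagents that add atoms: none
Why: Borohydride reduction of an aromatic aldehyde to the benzylic alcohol is chemoselective in the presence of aryl benzyl and methyl ethers.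

Step 3
Reactants: 3 [3,4-bis(benzyloxy)-5-methoxyphenyl]methanol
Product: 4 3,4-bis(benzyloxy)-5-methoxybenzyl bromide
Conditions: PBr3 (0.4 equiv), CH2Cl2, 0 °C; used crude
Reagents that add atoms: phosphorus tribromide, BrP(Br)Br
Why: Bromination of an electron-rich benzylic alcohol with PBr3 (displacement of the activated phosphite ester by bromide) is fast at 0 °C, and the solvolysis-prone bromide should be carried on without purification.

Step 4
Reactants: 5 4-(benzyloxy)benzyl chloride, 6 (S)-epichlorohydrin
Product: 8 (S)-4-[4-(benzyloxy)phenyl]-1-chlorobutan-2-ol, via Grignard reagent 7 (not isolated)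
Conditions: Mg (excess), THF, 0 °C, slow addition at high dilution; then 6, CuI (10 mol%), THF, −40 to 0 °C; aqueous work-up
Reagents that add atoms: none
Why: Copper-catalysed Grignard opening of a terminal epoxide proceeds by SN2 attack at the unsubstituted CH2 faster than displacement of the primary chloride, so the epichlorohydrin stereocentre passes unchanged into the (S)-carbinol that becomes C5.

Step 5
Reactants: 8 (S)-4-[4-(benzyloxy)phenyl]-1-chlorobutan-2-ol
Product: 10 (S)-1-[4-(benzyloxy)phenyl]hex-5-yn-3-ol, via epoxide 9 (not isolated)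
Conditions: lithium acetylide–ethylenediamine complex (3 equiv), DMSO, 0 °C to rt; aqueous work-up
Reagents that add atoms: lithium acetylide–ethylenediamine complex, [Li]C#C.NCCN
Why: One equivalent of acetylide serves as base so that the chlorohydrin closes by intramolecular Williamson reaction to terminal epoxide 9, which a second equivalent opens by SN2 attack at its CH2 terminus, the C5 stereocentre being a spectator in both events.

Step 6
Reactants: 10 (S)-1-[4-(benzyloxy)phenyl]hex-5-yn-3-ol, 4 3,4-bis(benzyloxy)-5-methoxybenzyl bromide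
Product: 11 (S)-1-[4-(benzyloxy)phenyl]hex-5-yn-3-yl 3,4-bis(benzyloxy)-5-methoxybenzyl ether
Conditions: NaH (1.2 equiv), THF–DMF, 0 °C; then 4, n-Bu4NI (cat.), 0 °C to rt
Reagents that add atoms: none
Why: Williamson etherification of the sodium alkoxide (the alcohol is far more acidic than the terminal alkyne) with the reactive benzylic bromide under iodide catalysis occurs at oxygen and does not touch the stereocentre.

Step 7
Reactants: 11 (S)-1-[4-(benzyloxy)phenyl]hex-5-yn-3-yl 3,4-bis(benzyloxy)-5-methoxybenzyl ether
Product: 12 (S)-4-{[3,4-bis(benzyloxy)-5-methoxybenzyl]oxy}-6-[4-(benzyloxy)phenyl]hex-1-en-2-yl acetate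
Conditions: AcOH (2 equiv), [Ru(p-cymene)Cl2]2 (cat.), P(2-furyl)3 (cat.), Na2CO3 (cat.), toluene, 80 °C
Reagents that add atoms: acetic acid, CC(=O)O
Why: Ruthenium-catalysed Markovnikov addition of a carboxylic acid to a terminal alkyne (hydro-acyloxylation) gives the 1-alken-2-yl acetate under near-neutral conditions that leave all ethers and the stereocentre untouched.

Step 8
Reactants: 12 (S)-4-{[3,4-bis(benzyloxy)-5-methoxybenzyl]oxy}-6-[4-(benzyloxy)phenyl]hex-1-en-2-yl acetate
Product: 14 (2S,6S)-2-[3,4-bis(benzyloxy)-5-methoxyphenyl]-6-{2-[4-(benzyloxy)phenyl]ethyl}oxan-4-one, via oxocarbenium ion 13 (not isolated)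
Conditions: DDQ (2 equiv), 2,6-dichloropyridine (4 equiv), LiClO4 (cat.), 4 Å MS, ClCH2CH2Cl, 0 °C to rt; aq NaHCO3
Reagents that add atoms: none
Why: DDQ takes one electron from the trioxygenated ring A and then the C1 hydrogen (net hydride abstraction) to give the aryl-conjugated (E)-oxocarbenium ion 13, whose C1 is attacked by the enol acetate terminus C2, and the resulting acetoxycarbenium ion at C3 sheds its acetyl group to leave the ketone. The closest known reaction type is the DDQ-mediated oxidative C–H cyclisation of p-methoxybenzyl and dimethoxybenzyl ethers onto tethered enol acetates, a Prins-type closure. The oxane closes in a 6-endo-trig mode (both the C1=O+ and the C2=C3 π bonds lie inside the new ring) through a chair transition state. The new C1 stereocentre is controlled by the existing C5 centre, because in the chair with the (E)-oxocarbenium geometry the ring-A aryl group and the C6–C7 side chain both sit equatorial, which should give the 2,6-cis (2S,6S) isomer. The step needs chemoselective oxidation of C1–H in the presence of three aryl benzyl ethers and the ring-B benzylic C7–H bonds; ring A is the most electron-rich arene and C1–H is the only C–H that is both benzylic to it and α to an ether oxygen, while the hindered pyridine buffers the acid and the ring carbonyl deactivates the product towards re-oxidation.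

Step 9
Reactants: 14 (2S,6S)-2-[3,4-bis(benzyloxy)-5-methoxyphenyl]-6-{2-[4-(benzyloxy)phenyl]ethyl}oxan-4-one
Product: 15 (2S,4S,6S)-2-[3,4-bis(benzyloxy)-5-methoxyphenyl]-6-{2-[4-(benzyloxy)phenyl]ethyl}oxan-4-ol
Conditions: L-Selectride (1.2 equiv), THF, −78 °C; aqueous work-up
Reagents that add atoms: none
Why: In the chair oxanone with both substituents equatorial, the bulky tri-sec-butylborohydride should attack from the equatorial direction (substrate-controlled diastereoselective ketone reduction) and give the axial alcohol trans to both ring substituents, which is the 3R carbinol of the open chain and hence the syn-1,3-diol relationship to C5.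

Step 10
Reactants: 15 (2S,4S,6S)-2-[3,4-bis(benzyloxy)-5-methoxyphenyl]-6-{2-[4-(benzyloxy)phenyl]ethyl}oxan-4-ol
Product: 16 (3R,5S)-1-(3,4-dihydroxy-5-methoxyphenyl)-7-(4-hydroxyphenyl)heptane-3,5-diol
Conditions: H2 (1 atm), Pd(OH)2/C, HCl (cat.), MeOH–EtOAc, rt, exclusion of air on work-up
Reagents that add atoms: none
Why: Palladium-catalysed hydrogenolysis removes the three O-benzyl groups and, assisted by acid and the para-oxygenated ring A, also cleaves the benzylic C1–O bond of the 2-aryloxane, which turns C1 into CH2 and frees the C5 hydroxyl without breaking any bond at the C3 or C5 stereocentres.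

Compound list
1 | 3,4-dihydroxy-5-methoxybenzaldehyde | COc1cc(C=O)cc(O)c1O | starting material
2 | 3,4-bis(benzyloxy)-5-methoxybenzaldehyde | COc1cc(C=O)cc(OCc2ccccc2)c1OCc1ccccc1 | intermediate
3 | [3,4-bis(benzyloxy)-5-methoxyphenyl]methanol | COc1cc(CO)cc(OCc2ccccc2)c1OCc1ccccc1 | intermediate
4 | 3,4-bis(benzyloxy)-5-methoxybenzyl bromide | COc1cc(CBr)cc(OCc2ccccc2)c1OCc1ccccc1 | intermediate
5 | 4-(benzyloxy)benzyl chloride | ClCc1ccc(OCc2ccccc2)cc1 | starting material
6 | (S)-epichlorohydrin | ClC[C@@H]1CO1 | starting material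
7 | [4-(benzyloxy)benzyl]magnesium chloride (formed in situ) | Cl[Mg]Cc1ccc(OCc2ccccc2)cc1 | intermediate
8 | (S)-4-[4-(benzyloxy)phenyl]-1-chlorobutan-2-ol | ClC[C@@H](O)CCc1ccc(OCc2ccccc2)cc1 | intermediate
9 | (S)-2-{2-[4-(benzyloxy)phenyl]ethyl}oxirane (formed in situ) | O(Cc1ccccc1)c1ccc(CC[C@H]2CO2)cc1 | intermediate
10 | (S)-1-[4-(benzyloxy)phenyl]hex-5-yn-3-ol | O(Cc1ccccc1)c1ccc(CC[C@H](O)CC#C)cc1 | intermediate
11 | (S)-1-[4-(benzyloxy)phenyl]hex-5-yn-3-yl 3,4-bis(benzyloxy)-5-methoxybenzyl ether | O(Cc1ccccc1)c1ccc(CC[C@H](OCc2cc(OC)c(OCc3ccccc3)c(OCc3ccccc3)c2)CC#C)cc1 | intermediate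
12 | (S)-4-{[3,4-bis(benzyloxy)-5-methoxybenzyl]oxy}-6-[4-(benzyloxy)phenyl]hex-1-en-2-yl acetate | O(Cc1ccccc1)c1ccc(CC[C@H](OCc2cc(OC)c(OCc3ccccc3)c(OCc3ccccc3)c2)CC(=C)OC(C)=O)cc1 | intermediate
13 | (E)-{(3S)-5-acetoxy-1-[4-(benzyloxy)phenyl]hex-5-en-3-yl}[3,4-bis(benzyloxy)-5-methoxybenzylidene]oxonium (formed in situ) | O(Cc1ccccc1)c1ccc(CC[C@H](/[O+]=C/c2cc(OC)c(OCc3ccccc3)c(OCc3ccccc3)c2)CC(=C)OC(C)=O)cc1 | intermediate
14 | (2S,6S)-2-[3,4-bis(benzyloxy)-5-methoxyphenyl]-6-{2-[4-(benzyloxy)phenyl]ethyl}oxan-4-one (2,6-cis) | O(Cc1ccccc1)c1ccc(CC[C@H]2CC(=O)C[C@@H](c3cc(OC)c(OCc4ccccc4)c(OCc4ccccc4)c3)O2)cc1 | intermediate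
15 | (2S,4S,6S)-2-[3,4-bis(benzyloxy)-5-methoxyphenyl]-6-{2-[4-(benzyloxy)phenyl]ethyl}oxan-4-ol (axial OH) | O(Cc1ccccc1)c1ccc(CC[C@H]2C[C@H](O)C[C@@H](c3cc(OC)c(OCc4ccccc4)c(OCc4ccccc4)c3)O2)cc1 | intermediate
16 | (3R,5S)-1-(3,4-dihydroxy-5-methoxyphenyl)-7-(4-hydroxyphenyl)heptane-3,5-diol | COc1cc(CC[C@@H](O)C[C@@H](O)CCc2ccc(O)cc2)cc(O)c1O | target

Total step count: 10.
Longest linear sequence: 8 steps (from 1 through steps 1, 2, 3, 6, 7, 8, 9 and 10; the branch from 5 and 6 joins at step 6 after two steps).

Steps most likely to fail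

1. Step 8. Hydride abstraction at C1 may be slow or misdirected, because the flanked 4-benzyloxy group of ring A is twisted out of conjugation and the ring is harder to ionise productively than a p-methoxybenzyl ether. Competing processes would be oxidation at the ring-B benzylic position, capture of the oxocarbenium ion by adventitious water with loss of the ring-A benzyl group, and over-oxidation of the product. The fallback avoids the oxidation and sets out from alkynol 10 and aldehyde 2. Compound 10 is converted into its alkoxide–acetylide dianion (n-BuLi, 2.1 equiv, THF, −78 °C) and added to 2, which should give (5S)-1-[3,4-bis(benzyloxy)-5-methoxyphenyl]-7-[4-(benzyloxy)phenyl]hept-2-yne-1,5-diol F1 as a mixture of C1 epimers of no consequence. Acid-catalysed Meyer–Schuster rearrangement of this electron-rich benzylic propargylic alcohol (cat. p-TsOH in wet CH2Cl2) should give (1E,5S)-1-[3,4-bis(benzyloxy)-5-methoxyphenyl]-7-[4-(benzyloxy)phenyl]-5-hydroxyhept-1-en-3-one F2. A 6-endo-trig oxa-Michael addition under thermodynamic control (Amberlyst-15, CH2Cl2, rt) should then place both substituents equatorial and return to the route at the cis-oxanone 14.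

2. Step 10. The ring C1–O bond may resist hydrogenolysis while the benzyl ethers fall, leaving a debenzylated oxane, or the acid may cause side reactions at the liberated catechol. The fallback sets out from 15 and separates the two events. Ionic hydrogenation (Et3SiH, BF3·OEt2, CH2Cl2, −40 to 0 °C, desilylating work-up) should ionise the C1–O bond to the para-benzyloxy-stabilised benzylic cation and trap it with hydride, giving (3R,5S)-1-[3,4-bis(benzyloxy)-5-methoxyphenyl]-7-[4-(benzyloxy)phenyl]heptane-3,5-diol F3. Neutral hydrogenolysis (H2, Pd/C, EtOAc–MeOH, rt) then removes the three benzyl groups and arrives at the target 16.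

3. Step 4. Wurtz-type homocoupling during formation of the p-alkoxybenzyl Grignard reagent may erode the mass balance, and the copper-catalysed opening may be incomplete. The fallback sets out from 5 and uses it as the electrophile instead. Coupling with allylmagnesium bromide (THF, 0 °C) should give 1-(benzyloxy)-4-(but-3-en-1-yl)benzene F4. Epoxidation (mCPBA, CH2Cl2, 0 °C) gives rac-2-{2-[4-(benzyloxy)phenyl]ethyl}oxirane F5. Hydrolytic kinetic resolution follows, with the enantiomer of the chiral (salen)Co(III) acetate catalyst that hydrolyses the (R)-epoxide and 0.55 equiv of H2O. This consumes the unwanted enantiomer as (R)-4-[4-(benzyloxy)phenyl]butane-1,2-diol F6, which is separated, and leaves the (S)-epoxide. The route is rejoined at epoxide 9, which is opened with lithium acetylide–ethylenediamine in DMSO as in the second half of step 5 to give 10.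

Further compounds
F1 | step 8 | (5S)-1-[3,4-bis(benzyloxy)-5-methoxyphenyl]-7-[4-(benzyloxy)phenyl]hept-2-yne-1,5-diol (C1 epimers) | O(Cc1ccccc1)c1ccc(CC[C@H](O)CC#CC(O)c2cc(OC)c(OCc3ccccc3)c(OCc3ccccc3)c2)cc1
F2 | step 8 | (1E,5S)-1-[3,4-bis(benzyloxy)-5-methoxyphenyl]-7-[4-(benzyloxy)phenyl]-5-hydroxyhept-1-en-3-one | O(Cc1ccccc1)c1ccc(CC[C@H](O)CC(=O)/C=C/c2cc(OC)c(OCc3ccccc3)c(OCc3ccccc3)c2)cc1
F3 | step 10 | (3R,5S)-1-[3,4-bis(benzyloxy)-5-methoxyphenyl]-7-[4-(benzyloxy)phenyl]heptane-3,5-diol | O(Cc1ccccc1)c1ccc(CC[C@H](O)C[C@H](O)CCc2cc(OC)c(OCc3ccccc3)c(OCc3ccccc3)c2)cc1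
F4 | step 4 | 1-(benzyloxy)-4-(but-3-en-1-yl)benzene | C=CCCc1ccc(OCc2ccccc2)cc1
F5 | step 4 | rac-2-{2-[4-(benzyloxy)phenyl]ethyl}oxirane | C1OC1CCc1ccc(OCc2ccccc2)cc1
F6 | step 4 | (R)-4-[4-(benzyloxy)phenyl]butane-1,2-diol | OC[C@H](O)CCc1ccc(OCc2ccccc2)cc1
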